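Early readings say little: Thursday's run still reads 94% substrate at 1.00 h, and each reading scatters by 2 percentage points. In the flask the catalyst charge is 2.00% of the substrate charged, so the contest at the end lies between substrate and product, and the late readings are the ones to watch.

the same everywhere: substrate 0.050 M

|  | free catalyst | remark | time |
|---|---|---|---|
| Thursday's | 0.50 mM | run made earlier |  |
| Monday's | 2 mM | run made earlier |  |
| flask | 1.0 mM |  | 6.0 h |

| run | time / h | substrate / % | catalyst intermediate B / % | product / % | catalyst intermediate A / % |
|---|---|---|---|---|---|
| Thursday's | 0.500 | 96 | 4 | 4 | 1 |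
| Thursday's | 1.00 | 94 | 1 | 8 | 2 |
| Thursday's | 1.50 | 87 | 4 | 8 | 0 |
| Thursday's | 2.00 | 81 | 0 | 18 | 1 |
| Thursday's | 2.50 | 81 | 0 | 18 | 0 |
| Thursday's | 3.00 | 78 | 2 | 23 | 2 |
| Thursday's | 4.00 | 75 | 2 | 31 | 5 |
| Monday's | 0.250 | 95 | 2 | 3 | 1 |
| Monday's | 0.417 | 95 | 4 | 13 | 2 |
| Monday's | 0.667 | 84 | 0 | 11 | 0 |
| Monday's | 1.00 | 82 | 4 | 18 | 1 |
| Monday's | 1.50 | 71 | 0 | 29 | 3 |
| Monday's | 2.50 | 57 | 0 | 43 | 2 |
| Monday's | 4.00 | 44 | 2 | 59 | 2 |

(standard deviation of a reading: 2 percentage points)

* where most of what was charged as substrate, at 6.0 h is found (catalyst intermediate B / substrate / product / catalyst intermediate A)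
* the largest share itself, whichever of these holds it, in percent of the substrate charged

- the earlier runs were read with a standard deviation of 2 points

The flask resembles Monday's run: same substrate, 1.0 mM of catalyst against 2 mM. At 4.00 h, averaging substrate lost with product formed gives a conversion of 28.0% on Thursday and 57.5% on Monday. Each conversion yields a pseudo-first-order constant, and the two yield the catalyst exponent, the power of the catalyst charge by which that constant grows at this substrate charge.

Thursday's constant: 0.0821 /h

Monday's constant: 0.214 /h

Catalyst exponent: 0.691

Flask's constant: 0.133 /h

Moving from Monday's catalyst to the flask's divides the constant by 1.61, while 6.0 h against 4.00 h multiplies the time by 1.50. The time gained is smaller than the constant lost, so the flask should end just behind Monday's last conversion. My reckoning leaves 45.1% substrate and makes 54.9% product, with product ahead.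

The forecast differs, naming substrate at 53% (range 47% to 61%) and saying “substrate narrowly holds the most”.

The flask gives product at 57.0%, with substrate at 42.6%.

    substrate + free catalyst → catalyst intermediate A (k = 19.7 /M/min)
    catalyst intermediate A ⇌ catalyst intermediate B (K = 2.70, k = 0.295 /min)
    catalyst intermediate B → free catalyst + product (k = 4.98 /min)
    2 free catalyst ⇌ resting dimer, settled at all times (K = 20300 /M)

At 6.00 h the flask's resting dimer, the catalyst's resting state, holds 67.2% of the catalyst charged, and free catalyst 12.9%. The exponent 0.691, read from two scattered runs, carries over to the neighbouring flask with 0.600 mM of catalyst and the same substrate: its constant is reckoned at 0.0931 /h, which gives an estimate of 57.2% substrate at 6.0 h. That neighbouring flask holds most of what was charged as substrate, which stands at 55%.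

(Readings and results come from a simulation with constants of no real substance.)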